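**Early share.** A ratio of 0.407 carries this flask. It is the J formed per L formed, the selectivity factor, read as the slope of J against L through the origin up to 2.50 h, and it bears the scatter of 0.5 percentage points.

| flask | E | D | remark | time |
|---|---|---|---|---|
| epsilon | 0.10 M | 1.5 equiv | the very flask that is asked about, followed so far |  |
| flask | 0.10 M | 1.50 equiv |  | 4.0 d |

- epsilon (time / h: J / %, L / %): 0.500: 1.6, 1.2; 1.33: 2.0, 3.7; 2.50: 2.4, 7.0; 4.00: 4.6, 8.6; 6.00: 6.5, 12.2; 8.00: 6.0, 13.5

(scatter of a reading: 0.5 percentage points)



- ratio of J to L at 50 min
- ratio of J to L at 10 h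
- ratio of J to L at 4.0 d
- which of J and L there is more of at 4.0 d

**Fraction kept.** Take J as staying where it forms. J divided by the share then counts the L ever formed, and the L standing over that count is the fraction kept, which is the share divided by the ratio of J to L. Pooling the readings from 4.00 h to 8.00 h, centred on 6.00 h, gives 81.7% kept, so on this reckoning L reads as already being lost.

**Own reckoning.** While formation is steady, the fraction lost grows with time, here at 0.0305 /h. That gives a ratio of 0.418 at 50 min and 0.586 at 10 h. With formation taken as steady up to 4.0 d, L levels off while J climbs, and the ratio comes to the share times twice that pace times the time, 2.39. This figure is more than 1, so this reckoning puts J ahead at 4.0 d.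

**The result.** The forecast gives 0.8, 0.55 and 8 with J ahead, holding that “L is the kinetic product and J the sink”. The flask gives 0.366, 0.578 and 4.73, with 41.7% J against 8.82% L at 4.00 d.

    E + D ⇌ L (K = 2.40 /M, k = 0.00370 /M/min)
    E + D ⇌ J (K = 630 /M, k = 0.00130 /M/min)
    L ⇌ Q (K = 0.620, k = 9.20 × 10⁻⁵ /min)
    E ⇌ G (K = 0.240, k = 4.90 × 10⁻⁴ /min)

**Where L goes.** In this flask L goes back to E and D with a half-life of 0.31 d, short against the 4.0 d of the run, while the back reaction of J does not show in the final ratio. The fraction kept has fallen to 8.60% at 4.00 d. The neighbour charged with 0.25 M of E stands at the ratio 0.366 at 50 min and keeps 6.91% at 4.0 d.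

All runs stem from a simulated flask on assumed constants, noise included.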